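**Retrosynthetic overview**
- The target flavone comes from its 2',4'-di-O-pivaloyl ester by methanolysis; the ring B phenols stay masked as electron-poor esters until ring C exists.
- Ring C is the only ring built and is closed last, by forming O1–C8a in a 1-(ring B aryl)-3-(2,3,4,5-tetramethoxyphenyl)propane-1,3-dione through anodic C–H/O–H coupling.
- The plan rests on C8a–H: it is the single aromatic C–H of ring A, para to the C6 methoxy and ortho to the C8 methoxy group, so the oxidized ring A can take up the C2 enol oxygen there without a phenol or halogen at C8a.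
- The diketone is cut at C2–C3 into 2,3,4,5-tetramethoxyacetophenone (Friedel–Crafts acetylation of 1,2,3,4-tetramethoxybenzene) and 2,4-bis(pivaloyloxy)-5-methoxybenzoyl chloride (from 2,4-dihydroxy-5-methoxybenzaldehyde).

Key step: step 6

Remark: the 1,3-diketone is drawn in its keto form although it should exist mainly as the enol, and the two tautomers are treated as one compound; both starting materials are taken as purchasable.

**Step 1**
Reactants: 1 1,2,3,4-tetramethoxybenzene
Product: 2 1-(2,3,4,5-tetramethoxyphenyl)ethan-1-one
Conditions: Ac2O, Sc(OTf)3 (cat.), MeNO2, 50 °C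
Reagents that add atoms: acetic anhydride, CC(=O)OC(C)=O
Why: Friedel–Crafts acylation in which the two free positions of 1 are equivalent by symmetry, so only one ketone can form, while a catalytic metal triflate with the anhydride avoids the stoichiometric hard Lewis acid that would cleave the methoxy group ortho to the new carbonyl, and the deactivated product should resist a second acylation.

**Step 2**
Reactants: 3 2,4-dihydroxy-5-methoxybenzaldehyde
Product: 4 2,4-bis(pivaloyloxy)-5-methoxybenzaldehyde
Conditions: PivCl, Et3N, DMAP (cat.), CH2Cl2, 0 °C to rt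
Reagents that add atoms: pivaloyl chloride, CC(C)(C)C(=O)Cl
Why: DMAP-catalysed O-acylation of both phenols, giving esters that lower the electron density of ring B for the anodic step and whose bulk slows acyl migration.

**Step 3**
Reactants: 4 2,4-bis(pivaloyloxy)-5-methoxybenzaldehyde
Product: 5 2,4-bis(pivaloyloxy)-5-methoxybenzoic acid
Conditions: NaClO2, NaH2PO4, 2-methylbut-2-ene, t-BuOH/THF/H2O, 0 °C to rt
Reagents that add atoms: sodium chlorite, [Na+].[O-]Cl=O
Why: Pinnick oxidation, in which chlorous acid converts the aldehyde into the acid at about pH 4 where aryl pivalates are stable, and the alkene scavenges the hypochlorous acid that could chlorinate ring B.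

**Step 4**
Reactants: 5 2,4-bis(pivaloyloxy)-5-methoxybenzoic acid
Product: 6 2,4-bis(pivaloyloxy)-5-methoxybenzoyl chloride
Conditions: (COCl)2, DMF (cat.), CH2Cl2, 0 °C to rt; evaporate, use crude
Reagents that add atoms: oxalyl chloride, O=C(Cl)C(=O)Cl
Why: Acid chloride formation through the Vilsmeier-type chloroiminium salt, under conditions mild enough for the aryl esters (O-acyl salicyloyl chlorides are stable compounds) and with volatile by-products only.

**Step 5**
Reactants: 2 1-(2,3,4,5-tetramethoxyphenyl)ethan-1-one; 6 2,4-bis(pivaloyloxy)-5-methoxybenzoyl chloride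
Product: 7 1-[2,4-bis(pivaloyloxy)-5-methoxyphenyl]-3-(2,3,4,5-tetramethoxyphenyl)propane-1,3-dione
Conditions: MgBr2·OEt2, i-Pr2NEt, CH2Cl2, 0 °C to rt; 1 M HCl work-up
Reagents that add atoms: none
Why: Crossed Claisen-type C-acylation under soft enolization, in which MgBr2 activates the ketone for deprotonation by the tertiary amine and the magnesium enolate is acylated on carbon to a chelated magnesium diketonate that is inert to further acylation, with no alkoxide or strong base present to attack the pivalates.

**Step 6**
Reactants: 7 1-[2,4-bis(pivaloyloxy)-5-methoxyphenyl]-3-(2,3,4,5-tetramethoxyphenyl)propane-1,3-dione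
Product: 8 2-[2,4-bis(pivaloyloxy)-5-methoxyphenyl]-5,6,7,8-tetramethoxy-4H-chromen-4-one
Conditions: graphite anode, Pt cathode, undivided cell, constant current (about 2.2 F/mol), n-Bu4NPF6, dry HFIP, rt
Reagents that add atoms: none
Why: Proposed new method: one-electron oxidation at graphite in HFIP should occur on the tetramethoxyaryl ring of the enol of 7, and once the enol leaves its O–H···O chelate by rotation about the C3–C4 bond (HFIP as hydrogen-bond donor should loosen the chelate), the oxygen on C2 adds to the ortho C–H carbon of ring A (future C8a); a second electron transfer and loss of the C8a proton and the enol proton should give the pyranone, while protons are reduced to H2 at the cathode. The closest known reactions are anodic dehydrogenative C–H/O–H lactonizations of 2-arylbenzoic acids to benzocoumarins and, for the same O1–C8a bond, base- or copper-mediated O-arylation of ortho-haloaryl 1,3-diketones to chromones. Ring C closes by O–C bond formation in a 6-exo-trig sense (counting the C8–C8a π bond of the oxidized arene) through a six-membered transition state, and no stereocenter is formed. Selectivity between the arenes is needed because the other enol oxygen could close in the same way onto the C–H of ring B next to its methoxy group; ring A with four methoxy groups should be oxidized at a clearly lower potential than ring B with one methoxy, two acyloxy groups and the aroyl carbonyl. Site selectivity on ring A follows from C8a being its only C–H, para to the C6 methoxy and ortho to the C8 methoxy group where the radical cation carries much of its charge, and proton loss makes attack there irreversible whereas ipso attack at the methoxylated ortho carbon is reversible. Over-oxidation should be limited by passing little more than 2 F per mol in dry medium, since ring A of 8 is conjugated to the pyranone carbonyl and water would open a path to quinones from the para-related C5/C8 methoxy pair.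

**Step 7**
Reactants: 8 2-[2,4-bis(pivaloyloxy)-5-methoxyphenyl]-5,6,7,8-tetramethoxy-4H-chromen-4-one
Product: 9 2-(2,4-dihydroxy-5-methoxyphenyl)-5,6,7,8-tetramethoxy-4H-chromen-4-one
Conditions: K2CO3, MeOH (degassed), rt; then 1 M HCl to pH 4
Reagents that add atoms: none
Why: Base-promoted transesterification (methanolysis) of the two aryl pivalates, which are labile because phenoxides are good leaving groups, while the five methyl ethers and the pyranone should be untouched at room temperature and acidification returns the neutral diphenol.

**Compound list**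
1 | 1,2,3,4-tetramethoxybenzene | COc1ccc(OC)c(OC)c1OC | starting material
2 | 1-(2,3,4,5-tetramethoxyphenyl)ethan-1-one | CC(=O)c1cc(OC)c(OC)c(OC)c1OC | intermediate
3 | 2,4-dihydroxy-5-methoxybenzaldehyde | COc1cc(C=O)c(O)cc1O | starting material
4 | 2,4-bis(pivaloyloxy)-5-methoxybenzaldehyde | COc1cc(C=O)c(OC(=O)C(C)(C)C)cc1OC(=O)C(C)(C)C | intermediate
5 | 2,4-bis(pivaloyloxy)-5-methoxybenzoic acid | COc1cc(C(=O)O)c(OC(=O)C(C)(C)C)cc1OC(=O)C(C)(C)C | intermediate
6 | 2,4-bis(pivaloyloxy)-5-methoxybenzoyl chloride | COc1cc(C(=O)Cl)c(OC(=O)C(C)(C)C)cc1OC(=O)C(C)(C)C | intermediate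
7 | 1-[2,4-bis(pivaloyloxy)-5-methoxyphenyl]-3-(2,3,4,5-tetramethoxyphenyl)propane-1,3-dione | COc1cc(C(=O)CC(=O)c2cc(OC)c(OC)c(OC)c2OC)c(OC(=O)C(C)(C)C)cc1OC(=O)C(C)(C)C | intermediate
8 | 2-[2,4-bis(pivaloyloxy)-5-methoxyphenyl]-5,6,7,8-tetramethoxy-4H-chromen-4-one | COc1cc(-c2cc(=O)c3c(OC)c(OC)c(OC)c(OC)c3o2)c(OC(=O)C(C)(C)C)cc1OC(=O)C(C)(C)C | intermediate
9 | 2-(2,4-dihydroxy-5-methoxyphenyl)-5,6,7,8-tetramethoxy-4H-chromen-4-one | COc1cc(-c2cc(=O)c3c(OC)c(OC)c(OC)c(OC)c3o2)c(O)cc1O | target

**Total step count:** 7
**Longest linear sequence:** 6 steps (3 → 4 → 5 → 6 → 7 → 8 → 9)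

**Steps most likely to fail**

Step 6. Electron transfer may take place from the enol π system instead of ring A and lead to radical coupling at C3. The oxygen may also add at the methoxylated ortho carbon, or product 8 may be oxidized further. The fallback uses known chemistry, sets out from ketone 2 and returns to the route at 8. Nuclear bromination of 2 at its only ring C–H (NBS, MeCN, rt) should give 1-(2-bromo-3,4,5,6-tetramethoxyphenyl)ethan-1-one F1. Soft-enolization acylation of this ketone with acid chloride 6 (MgBr2·OEt2, i-Pr2NEt, CH2Cl2) should give 1-[2,4-bis(pivaloyloxy)-5-methoxyphenyl]-3-(2-bromo-3,4,5,6-tetramethoxyphenyl)propane-1,3-dione F2. Intramolecular Ullmann-type O-arylation of its diketonate (CuI, monovalent copper, 1,10-phenanthroline, K2CO3, DMF, 90 °C) then closes the same O1–C8a bond and gives 8.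

Step 5. The pivaloyl group ortho to the new diketone may migrate to the magnesium diketonate oxygen through a six-membered transition state, after which the freed phenol can close onto the ring A carbonyl to the isomeric chromone; double acylation is a second risk. The fallback sets out from ketone 2 and aldehyde 4 and returns at 7, without acid 5 or chloride 6. Silylation of 2 (TMSOTf, Et3N, CH2Cl2, 0 °C) should give trimethyl{[1-(2,3,4,5-tetramethoxyphenyl)ethenyl]oxy}silane F3. Its Mukaiyama aldol addition to 4 (BF3·OEt2, CH2Cl2, −78 °C) should give racemic 3-[2,4-bis(pivaloyloxy)-5-methoxyphenyl]-3-hydroxy-1-(2,3,4,5-tetramethoxyphenyl)propan-1-one F4. Dess–Martin oxidation (CH2Cl2, rt) of the secondary alcohol then gives 7 and removes the stereocenter.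

Step 1. The methoxy group ortho to the new carbonyl may be cleaved by Lewis-acid chelation, or the catalytic acylation may stall through binding of the product ketone to the catalyst. The fallback sets out from 1 and returns at 2. Directed ortho-lithiation of 1 (n-BuLi, TMEDA, THF, 0 °C) should give (2,3,4,5-tetramethoxyphenyl)lithium F5, which is acylated with N-methoxy-N-methylacetamide (−78 °C to rt, aqueous NH4Cl quench) to give 2 under base-only conditions.

**Further compounds**
F1 | step 6 | 1-(2-bromo-3,4,5,6-tetramethoxyphenyl)ethan-1-one | CC(=O)c1c(Br)c(OC)c(OC)c(OC)c1OC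
F2 | step 6 | 1-[2,4-bis(pivaloyloxy)-5-methoxyphenyl]-3-(2-bromo-3,4,5,6-tetramethoxyphenyl)propane-1,3-dione | COc1cc(C(=O)CC(=O)c2c(Br)c(OC)c(OC)c(OC)c2OC)c(OC(=O)C(C)(C)C)cc1OC(=O)C(C)(C)C
F3 | step 5 | trimethyl{[1-(2,3,4,5-tetramethoxyphenyl)ethenyl]oxy}silane | C=C(O[Si](C)(C)C)c1cc(OC)c(OC)c(OC)c1OC
F4 | step 5 | racemic 3-[2,4-bis(pivaloyloxy)-5-methoxyphenyl]-3-hydroxy-1-(2,3,4,5-tetramethoxyphenyl)propan-1-one | COc1cc(C(O)CC(=O)c2cc(OC)c(OC)c(OC)c2OC)c(OC(=O)C(C)(C)C)cc1OC(=O)C(C)(C)C
F5 | step 1 | (2,3,4,5-tetramethoxyphenyl)lithium | [Li]c1cc(OC)c(OC)c(OC)c1OC
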